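**Retrosynthetic overview**

- The last operation joins two pieces and makes the only new ring. It cuts the C4–C5 bond of the 5-hydroxy-2,2,6,6-tetramethylcyclohex-4-ene-1,3-dione ring (intramolecular Claisen; ring C5 becomes a methyl ester carbon) together with the aryl–CH bond (enantioselective Friedel–Crafts conjugate addition, which sets the single stereocentre). This leads back to the acylphloroglucinol and an acyclic (E)-enone 3,5-diketo ester.
- The enone diketo ester comes from an aldol/oxidation pair between (E)-5-phenylpent-2-enal (Wittig from 3-phenylpropanal) and methyl 2,2,4-trimethyl-3-oxopentanoate (methanolysis of dimethylketene dimer). The acylphloroglucinol comes from C-acylation of 2-methylphloroglucinol.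
- Ring order: all three benzene rings are bought; the trione ring is the only ring formed and is closed last.
- Enabling feature: ring carbons C2 and C6 are quaternary (gem-dimethyl), so in the open chain the future ring C4 is the only enolisable carbon of the tricarbonyl array and has one ester to close on. The ring C1/C3 carbonyl pair, held by quaternary C2, is a non-enolisable 1,3-diketone that can chelate a chiral Lewis acid. The closed ring is a vinylogous acid whose enolate is the thermodynamic sink, and the phloroglucinol ring has exactly one free C–H between two OH groups.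

Key step: step 6

Remark: the trione ring is drawn as one of two degenerate enol tautomers, so the two carbons flanking ring C4 are equivalent; the descriptor (R) refers to the drawn form.

**Step 1**
Reactants: 1 2-methylbenzene-1,3,5-triol (2-methylphloroglucinol); 2 3-phenylpropanoyl chloride
Product: 3 1-(2,4,6-trihydroxy-3-methylphenyl)-3-phenylpropan-1-one
Conditions: AlCl3 (3.5 equiv), PhNO2/CH2Cl2, 0 °C to 60 °C; ice/aq. HCl
Reagents that add atoms: none
Why: Friedel–Crafts acylation of the highly activated ring; the two free positions of 1 are equivalent, so one regioisomer should form, and the new acyl group deactivates the ring against a second acylation.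

**Step 2**
Reactants: 4 2,2,4,4-tetramethylcyclobutane-1,3-dione (dimethylketene dimer)
Product: 5 methyl 2,2,4-trimethyl-3-oxopentanoate
Conditions: NaOMe (2 mol%), MeOH, rt to 50 °C
Reagents that add atoms: methanol, CO
Why: Methoxide-catalysed ring-opening methanolysis (strain-driven retro-Claisen cleavage) of the non-enolisable cyclobutane-1,3-dione, the standard entry to this keto ester.

**Step 3**
Reactants: 6 3-phenylpropanal
Product: 7 (E)-5-phenylpent-2-enal
Conditions: Ph3P=CHCHO (1.1 equiv), toluene, 80 °C
Reagents that add atoms: (triphenylphosphoranylidene)acetaldehyde, O=CC=P(c1ccccc1)(c1ccccc1)c1ccccc1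
Why: Wittig olefination with the stabilised formylmethylene ylide should give the (E)-enal selectively.

**Step 4**
Reactants: 5 methyl 2,2,4-trimethyl-3-oxopentanoate; 7 (E)-5-phenylpent-2-enal
Product: 8 methyl (E)-5-hydroxy-2,2,4,4-tetramethyl-3-oxo-9-phenylnon-6-enoate (racemic at C5)
Conditions: LiN(iPr)2 (1.05 equiv), THF, −78 °C; then 7, −78 °C; AcOH quench at −78 °C
Reagents that add atoms: none
Why: Directed aldol addition: 5 can be deprotonated only at the isopropyl methine, and the tetrasubstituted lithium enolate should add 1,2 to the enal at −78 °C; the carbinol centre forms as a racemate and is removed in step 5.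

**Step 5**
Reactants: 8 methyl (E)-5-hydroxy-2,2,4,4-tetramethyl-3-oxo-9-phenylnon-6-enoate
Product: 9 methyl (E)-2,2,4,4-tetramethyl-3,5-dioxo-9-phenylnon-6-enoate
Conditions: Dess–Martin periodinane (1.3 equiv), CH2Cl2, 0 °C to rt
Reagents that add atoms: none
Why: Dess–Martin oxidation of the secondary allylic alcohol under non-basic conditions should give the enone without retro-aldol cleavage and leave the (E)-alkene and the ester untouched.

**Step 6**
Reactants: 3 1-(2,4,6-trihydroxy-3-methylphenyl)-3-phenylpropan-1-one; 9 methyl (E)-2,2,4,4-tetramethyl-3,5-dioxo-9-phenylnon-6-enoate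
Product: 11 5-hydroxy-2,2,6,6-tetramethyl-4-{(1R)-3-phenyl-1-[2,4,6-trihydroxy-3-methyl-5-(3-phenylpropanoyl)phenyl]propyl}cyclohex-4-ene-1,3-dione (target), via conjugate-addition keto ester 10 (not isolated)
Conditions: Ni(ClO4)2·6H2O (10 mol%), DBFOX/Ph [4,6-dibenzofurandiyl-2,2'-bis(4-phenyloxazoline)] (10 mol%, the enantiomer that delivers (S)-10), 2,2,6,6-tetramethylpiperidine (10 mol%), THF, 0 °C to rt; then LiN(SiMe3)2 (6 equiv), −78 to −20 °C; AcOH quench at −78 °C, work-up at pH 4–5 without heating
Reagents that add atoms: none
Why: Proposed new method: the divalent-nickel DBFOX aqua complex should bind the C3/C5 1,3-diketone of 9 as a six-membered chelate, holding the (E)-enone s-cis and lowering its LUMO, so that the one free ring carbon of 3 (as its amine-generated phenoxide) adds to C7 to give 10, after which LiN(SiMe3)2 converts 10 into its triphenoxide C6-enolate, which attacks the C1 ester carbonyl and expels methoxide to leave the triketone enolate as the thermodynamic sink. The closest known reaction types are divalent-nickel-catalysed conjugate addition of acylphloroglucinols to alkylidene 1,3-dicarbonyl compounds, DBFOX/nickel-catalysed enantioselective conjugate additions to chelating 3-enoyl-oxazolidinones, and the base-mediated Dieckmann-type cyclisation of methyl 2,2,4,4-tetramethyl-3,5-dioxohexanoate to syncarpic acid; new are the singly activated acyclic diketo enone as acceptor and the union of the two events in one flask. The trione ring closes in the 6-(enolendo)-exo-trig mode between chain C6 (ring C4) and chain C1 (ring C5), favoured by the Thorpe–Ingold effect of the two CMe2 groups. The single stereocentre is set in the conjugate addition under catalyst control: by analogy with crotonoyl-oxazolidinone additions the 4-phenyl groups of the required ligand enantiomer are expected to shield the C7 Re face, so the arene should enter on the Si face to give (S)-10, which is (R)-11 after closure by a change of CIP priorities only, and the centre carries no acidic hydrogen, so the cold base stage should not touch it. The step needs C-alkylation at one ring position, secured by the single free C–H of 3 between two OH groups and by the reversibility of oxa-Michael addition, and enolisation at C6 alone, secured by the quaternary C2 and C4 of the chain, while the only other acidic CH2 (next to the aryl ketone) is deactivated by the phenoxides and has no carbonyl within reach of a five- or six-membered closure. C- over O-acylation of the enolate is secured thermodynamically, because an enol lactone from O-attack is reopened by methoxide whereas the C-acylated triketone enolate is not.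

**Compound list**

1 | 2-methylbenzene-1,3,5-triol (2-methylphloroglucinol) | Cc1c(O)cc(O)cc1O | starting material
2 | 3-phenylpropanoyl chloride | O=C(Cl)CCc1ccccc1 | starting material
3 | 1-(2,4,6-trihydroxy-3-methylphenyl)-3-phenylpropan-1-one | Cc1c(O)c(C(=O)CCc2ccccc2)c(O)cc1O | intermediate
4 | 2,2,4,4-tetramethylcyclobutane-1,3-dione | CC1(C)C(=O)C(C)(C)C1=O | starting material
5 | methyl 2,2,4-trimethyl-3-oxopentanoate | COC(=O)C(C)(C)C(=O)C(C)C | intermediate
6 | 3-phenylpropanal | O=CCCc1ccccc1 | starting material
7 | (E)-5-phenylpent-2-enal | O=C/C=C/CCc1ccccc1 | intermediate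
8 | methyl (E)-5-hydroxy-2,2,4,4-tetramethyl-3-oxo-9-phenylnon-6-enoate (racemic) | COC(=O)C(C)(C)C(=O)C(C)(C)C(O)/C=C/CCc1ccccc1 | intermediate
9 | methyl (E)-2,2,4,4-tetramethyl-3,5-dioxo-9-phenylnon-6-enoate | COC(=O)C(C)(C)C(=O)C(C)(C)C(=O)/C=C/CCc1ccccc1 | intermediate
10 | methyl (7S)-2,2,4,4-tetramethyl-3,5-dioxo-9-phenyl-7-[2,4,6-trihydroxy-3-methyl-5-(3-phenylpropanoyl)phenyl]nonanoate (not isolated) | Cc1c(O)c(C(=O)CCc2ccccc2)c(O)c([C@@H](CCc2ccccc2)CC(=O)C(C)(C)C(=O)C(C)(C)C(=O)OC)c1O | intermediate
11 | 5-hydroxy-2,2,6,6-tetramethyl-4-{(1R)-3-phenyl-1-[2,4,6-trihydroxy-3-methyl-5-(3-phenylpropanoyl)phenyl]propyl}cyclohex-4-ene-1,3-dione | Cc1c(O)c(C(=O)CCc2ccccc2)c(O)c([C@@H](CCc2ccccc2)C2=C(O)C(C)(C)C(=O)C(C)(C)C2=O)c1O | target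

**Step count and risks**

Total step count: 6. Longest linear sequence: 4 steps (steps 3, 4, 5, 6 or steps 2, 4, 5, 6).

Steps most likely to fail:

1. Step 6 (proposed new method). What may go wrong:
   - poor facial selectivity or slow turnover in the conjugate addition to a singly activated enone, because the polyphenol ketone competes for the metal;
   - erosion of enantiopurity by retro-Michael ionisation in the basic stage;
   - chain cleavage by released methoxide (retro-Claisen) outrunning ring closure.

   Fallback with known chemistry, setting out from 5 and returning at 11: the lithium enolate of 5 (LiN(iPr)2, THF, −78 °C) is acetylated with acetyl chloride to methyl 2,2,4,4-tetramethyl-3,5-dioxohexanoate F1. NaOMe in MeOH closes the same ring bond by Dieckmann cyclisation to 5-hydroxy-2,2,6,6-tetramethylcyclohex-4-ene-1,3-dione (syncarpic acid) F2. Knoevenagel condensation with 6 (L-proline, CH2Cl2) should give 2,2,4,4-tetramethyl-6-(3-phenylpropylidene)cyclohexane-1,3,5-trione F3. Michael addition of 3 (NaH cat., THF) should give the racemic target F4. Preparative HPLC on a chiral stationary phase then delivers 11, and the (S)-enantiomer F5 is discarded.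

2. Step 4. What may go wrong: retro-aldol fragmentation of the hindered lithium aldolate on warming, lactonisation of the aldolate onto the methyl ester, and competing 1,4-addition to the enal.

   Fallback setting out from 7 (with 5) and returning at 9: Pinnick oxidation of 7 (NaClO2, NaH2PO4, 2-methylbut-2-ene, tBuOH/H2O) gives (E)-5-phenylpent-2-enoic acid F6. Oxalyl chloride with catalytic DMF in CH2Cl2 gives (E)-5-phenylpent-2-enoyl chloride F7. The lithium enolate of 5 (LiN(iPr)2, THF, −78 °C) is C-acylated with F7, modelled on its acetylation, and should give 9 directly without passing through 8 or the oxidation.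

3. Step 3. What may go wrong: a second homologation of the product enal by the ylide, and incomplete conversion.

   Fallback setting out from 6 and returning at 7: Horner–Wadsworth–Emmons olefination of 6 with triethyl phosphonoacetate (NaH, THF) gives ethyl (E)-5-phenylpent-2-enoate F8. Reduction with iBu2AlH (CH2Cl2, −78 °C) gives (E)-5-phenylpent-2-en-1-ol F9. Oxidation with MnO2 (CH2Cl2, rt) gives 7.

**Further compounds**

F1 | step 6 | methyl 2,2,4,4-tetramethyl-3,5-dioxohexanoate | COC(=O)C(C)(C)C(=O)C(C)(C)C(C)=O
F2 | step 6 | 5-hydroxy-2,2,6,6-tetramethylcyclohex-4-ene-1,3-dione (syncarpic acid) | CC1(C)C(=O)C=C(O)C(C)(C)C1=O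
F3 | step 6 | 2,2,4,4-tetramethyl-6-(3-phenylpropylidene)cyclohexane-1,3,5-trione | CC1(C)C(=O)C(=CCCc2ccccc2)C(=O)C(C)(C)C1=O
F4 | step 6 | racemic 5-hydroxy-2,2,6,6-tetramethyl-4-{3-phenyl-1-[2,4,6-trihydroxy-3-methyl-5-(3-phenylpropanoyl)phenyl]propyl}cyclohex-4-ene-1,3-dione | Cc1c(O)c(C(=O)CCc2ccccc2)c(O)c(C(CCc2ccccc2)C2=C(O)C(C)(C)C(=O)C(C)(C)C2=O)c1O
F5 | step 6 | 5-hydroxy-2,2,6,6-tetramethyl-4-{(1S)-3-phenyl-1-[2,4,6-trihydroxy-3-methyl-5-(3-phenylpropanoyl)phenyl]propyl}cyclohex-4-ene-1,3-dione | Cc1c(O)c(C(=O)CCc2ccccc2)c(O)c([C@H](CCc2ccccc2)C2=C(O)C(C)(C)C(=O)C(C)(C)C2=O)c1O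
F6 | step 4 | (E)-5-phenylpent-2-enoic acid | OC(=O)/C=C/CCc1ccccc1
F7 | step 4 | (E)-5-phenylpent-2-enoyl chloride | ClC(=O)/C=C/CCc1ccccc1
F8 | step 3 | ethyl (E)-5-phenylpent-2-enoate | CCOC(=O)/C=C/CCc1ccccc1
F9 | step 3 | (E)-5-phenylpent-2-en-1-ol | OC/C=C/CCc1ccccc1
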